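## Retrosynthetic overview
1. Target 17 comes from reductive N–O cleavage of the bis(N‑benzyloxy) tetracycle 16. Compound 16 comes from radical removal of the C12 oxygen, which serves only as a stereochemical relay, from cycloadduct 13.
2. Ring D (the imidazolidinone), both C–N bonds and both stereocentres (C6, C10) form in one (3+2) cycloaddition. The partners are diaza‑oxyallyl cation 12 (from urea 11) and the C6=C10 enamide 8, and addition occurs anti to the C12 silyloxy group.
3. Enamide 8 comes from dehydration of hemiaminal 6. Ring B closes when the pyrrole N–H traps the aldehyde made from ester 4.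
4. Amide 4 comes from trans‑4‑hydroxy‑L‑proline methyl ester (ring C, the only source of chirality) and 4,5‑dibromo‑2‑(trichloroacetyl)pyrrole (ring A with both bromines).
5. Ring order: A and C are bought, B forms in step 2, D forms in step 5.

Assumption: 1, 2 and 9 are catalogue compounds.

Numbering: phakellstatin numbering is used throughout. C6 is the aminal CH between pyrrole N and urea N. C10 is the quaternary aminal carbon. C11–C12–C13 are the pyrrolidine carbons running from C10 to amide N9, and C12 is the former C4 of hydroxyproline.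

## Route

Step 1
Reactants: 1 trans‑4‑hydroxy‑L‑proline methyl ester hydrochloride; 2 4,5‑dibromo‑2‑(trichloroacetyl)pyrrole
Product: 4 methyl (2S,4R)‑4‑(tert‑butyldiphenylsilyloxy)‑1‑(4,5‑dibromo‑1H‑pyrrole‑2‑carbonyl)pyrrolidine‑2‑carboxylate, via methyl (2S,4R)‑1‑(4,5‑dibromo‑1H‑pyrrole‑2‑carbonyl)‑4‑hydroxypyrrolidine‑2‑carboxylate 3 (not isolated)
Conditions: Et3N, DMF, rt; then imidazole, TBDPSCl, rt (one pot)
Reagents that add atoms: tert‑butyl(chloro)diphenylsilane (TBDPSCl), CC(C)(C)[Si](Cl)(c1ccccc1)c1ccccc1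
Why: The trichloromethyl ketone acts as an acid‑chloride surrogate (haloform‑type acyl substitution, CHCl3 leaves) and acylates only the ring nitrogen, after which imidazole‑promoted silylation caps the free secondary alcohol in the same DMF solution, leaving both Hyp stereocentres untouched.

Step 2
Reactants: 4 silyl ether ester
Product: 6 tricyclic hemiaminal (rings A‑B‑C; 6‑OH as an epimer mixture, 10S‑H, 12R‑OTBDPS), via (2S,4R)‑4‑(tert‑butyldiphenylsilyloxy)‑1‑(4,5‑dibromo‑1H‑pyrrole‑2‑carbonyl)pyrrolidine‑2‑carbaldehyde 5 (not isolated)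
Conditions: DIBAL‑H (2.2 equiv), CH2Cl2, −78 °C; aqueous work‑up
Reagents that add atoms: none
Why: This partial ester reduction stops at the tetrahedral aluminium hemiacetal at −78 °C (the first equivalent only deprotonates the pyrrole N–H; the tertiary amide, aryl bromides and silyl ether are inert), and the released aldehyde is trapped at once by the pyrrole N–H as the six‑membered hemiaminal, whose C6/C10 configurations do not matter because both carbons become sp2 in step 3.

Step 3
Reactants: 6 tricyclic hemiaminal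
Product: 8 tricyclic enamide (dibromo‑dipyrrolopyrazinone with a C6=C10 double bond and (12R)‑OTBDPS), via the 6‑O‑mesylate of the hemiaminal 7 (not isolated)
Conditions: MsCl, Et3N, CH2Cl2, 0 °C → rt
Reagents that add atoms: none
Why: In this mesylation/β‑elimination the aminal‑type mesylate ionises with help from the pyrrole nitrogen and loses the C10 proton to give the conjugated enamide, while the silyl ether is no leaving group, so ring C cannot aromatise and C12 (R) remains as the sole stereocentre.

Step 4
Reactants: 9 O‑benzylhydroxylamine hydrochloride (2 equiv)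
Product: 11 1,3‑bis(benzyloxy)urea, via N‑(benzyloxy)‑1H‑imidazole‑1‑carboxamide 10 (not isolated)
Conditions: CDI (0.5 equiv), THF, rt → 60 °C
Reagents that add atoms: 1,1'‑carbonyldiimidazole (CDI), O=C(n1ccnc1)n1ccnc1
Why: Two acyl substitutions take place at CDI, and the imidazole set free (pKaH about 7) is basic enough to liberate the weakly basic alkoxyamine (pKaH about 4.7) from its salt, so no further base is needed.

Step 5
Reactants: 8 tricyclic enamide; 11 1,3‑bis(benzyloxy)urea
Product: 13 (6R,10S,12R)‑N,N'‑bis(benzyloxy)‑12‑(tert‑butyldiphenylsilyloxy)dibromophakellstatin (urea ring cis‑fused and anti to the silyloxy group), via 1,3‑bis(benzyloxy)‑1,3‑diaza‑oxyallyl cation 12 (not isolated)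
Conditions: PhI(OAc)2 (1.5 equiv), 11 (1.5 equiv), HFIP/CH2Cl2, 0 °C → rt; chromatography
Reagents that add atoms: none
Why: PhI(OAc)2 oxidises the bis(alkoxy)urea to the alkoxy‑stabilised diaza‑oxyallyl cation, which adds suprafacially across the electron‑rich C6=C10 enamide in a (3+2) cycloaddition (cis fusion is the only possibility) from the face opposite the bulky (12R)‑silyloxy group, setting C6 and C10 with the geometry of the target; the pyrrole is blocked by its bromines, and the minor facial isomer is removed by chromatography so that the ee of Hyp is carried through.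

Step 6
Reactants: 13 cycloadduct
Product: 14 (6R,10S,12R)‑N,N'‑bis(benzyloxy)‑12‑hydroxydibromophakellstatin
Conditions: TBAF, AcOH, THF, rt
Reagents that add atoms: none
Why: Fluoride‑driven desilylation (Si–F bond strength), buffered with AcOH so that the amide, aminals, N–O bonds and aryl bromides are untouched, with no change at any stereocentre.

Step 7
Reactants: 14 alcohol
Product: 15 (6R,10S,12R)‑N,N'‑bis(benzyloxy)‑12‑(phenoxythiocarbonyloxy)dibromophakellstatin
Conditions: PhOC(S)Cl, DMAP, MeCN, rt
Reagents that add atoms: O‑phenyl chlorothionoformate, S=C(Cl)Oc1ccccc1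
Why: DMAP‑mediated thioacylation of the only protic group in the molecule (both urea nitrogens are still masked as N–OBn) gives the radical precursor with retention at C12.

Step 8
Reactants: 15 thionocarbonate
Product: 16 (6R,10S)‑N,N'‑bis(benzyloxy)dibromophakellstatin
Conditions: (Me3Si)3SiH (1.3 equiv), AIBN (cat.), toluene, 85 °C
Reagents that add atoms: none
Why: In this Barton–McCombie deoxygenation the silyl radical adds to C=S roughly two orders of magnitude faster than it abstracts bromine from an aryl bromide, β‑scission gives the secondary C12 radical, which takes H from the silane, so the relay stereocentre is erased while C6 and C10 are not involved.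

Step 9
Reactants: 16 bis(N‑benzyloxy) tetracycle
Product: 17 (6S,10R)‑dibromophakellstatin
Conditions: SmI2 (5 equiv), THF (no HMPA), 0 °C → rt; aqueous work‑up
Reagents that add atoms: none
Why: Single‑electron reductive N–O cleavage of the two N‑acyl alkoxyamine units is fast with SmI2 in HMPA‑free THF, where aryl bromides are not reduced; no bond to C6 or C10 is broken, and the descriptors change from 6R,10S to 6S,10R only because the CIP priority of the urea nitrogens drops when OBn becomes H.

## Compound list
1 | trans‑4‑hydroxy‑L‑proline methyl ester hydrochloride | Cl.COC(=O)[C@@H]1C[C@@H](O)CN1 | starting material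
2 | 4,5‑dibromo‑2‑(trichloroacetyl)pyrrole | O=C(c1cc(Br)c(Br)[nH]1)C(Cl)(Cl)Cl | starting material
3 | methyl (2S,4R)‑1‑(4,5‑dibromo‑1H‑pyrrole‑2‑carbonyl)‑4‑hydroxypyrrolidine‑2‑carboxylate | COC(=O)[C@@H]1C[C@@H](O)CN1C(=O)c1cc(Br)c(Br)[nH]1 | intermediate
4 | methyl (2S,4R)‑4‑(tert‑butyldiphenylsilyloxy)‑1‑(4,5‑dibromo‑1H‑pyrrole‑2‑carbonyl)pyrrolidine‑2‑carboxylate | COC(=O)[C@@H]1C[C@@H](O[Si](c2ccccc2)(c2ccccc2)C(C)(C)C)CN1C(=O)c1cc(Br)c(Br)[nH]1 | intermediate
5 | (2S,4R)‑4‑(tert‑butyldiphenylsilyloxy)‑1‑(4,5‑dibromo‑1H‑pyrrole‑2‑carbonyl)pyrrolidine‑2‑carbaldehyde | O=C[C@@H]1C[C@@H](O[Si](c2ccccc2)(c2ccccc2)C(C)(C)C)CN1C(=O)c1cc(Br)c(Br)[nH]1 | intermediate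
6 | tricyclic hemiaminal (6‑OH epimers, 10S, 12R‑OTBDPS) | O=C1c2cc(Br)c(Br)n2C(O)[C@@H]2C[C@@H](O[Si](c3ccccc3)(c3ccccc3)C(C)(C)C)CN12 | intermediate
7 | 6‑O‑mesylate of the hemiaminal | O=C1c2cc(Br)c(Br)n2C(OS(C)(=O)=O)[C@@H]2C[C@@H](O[Si](c3ccccc3)(c3ccccc3)C(C)(C)C)CN12 | intermediate
8 | tricyclic enamide (C6=C10, 12R‑OTBDPS) | O=C1c2cc(Br)c(Br)n2C=C2C[C@@H](O[Si](c3ccccc3)(c3ccccc3)C(C)(C)C)CN12 | intermediate
9 | O‑benzylhydroxylamine hydrochloride | Cl.NOCc1ccccc1 | starting material
10 | N‑(benzyloxy)‑1H‑imidazole‑1‑carboxamide | O=C(NOCc1ccccc1)n1ccnc1 | intermediate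
11 | 1,3‑bis(benzyloxy)urea | O=C(NOCc1ccccc1)NOCc1ccccc1 | intermediate
12 | 1,3‑bis(benzyloxy)‑1,3‑diaza‑oxyallyl cation (zwitterion, oxonium resonance form) | [O-]C(=NOCc1ccccc1)N=[O+]Cc1ccccc1 | intermediate
13 | (6R,10S,12R)‑N,N'‑bis(benzyloxy)‑12‑(tert‑butyldiphenylsilyloxy)dibromophakellstatin | O=C1N(OCc2ccccc2)[C@H]2n3c(cc(Br)c3Br)C(=O)N3C[C@H](O[Si](c4ccccc4)(c4ccccc4)C(C)(C)C)C[C@]23N1OCc1ccccc1 | intermediate
14 | (6R,10S,12R)‑N,N'‑bis(benzyloxy)‑12‑hydroxydibromophakellstatin | O=C1N(OCc2ccccc2)[C@H]2n3c(cc(Br)c3Br)C(=O)N3C[C@H](O)C[C@]23N1OCc1ccccc1 | intermediate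
15 | (6R,10S,12R)‑N,N'‑bis(benzyloxy)‑12‑(phenoxythiocarbonyloxy)dibromophakellstatin | O=C1N(OCc2ccccc2)[C@H]2n3c(cc(Br)c3Br)C(=O)N3C[C@H](OC(=S)Oc4ccccc4)C[C@]23N1OCc1ccccc1 | intermediate
16 | (6R,10S)‑N,N'‑bis(benzyloxy)dibromophakellstatin | O=C1N(OCc2ccccc2)[C@H]2n3c(cc(Br)c3Br)C(=O)N3CCC[C@]23N1OCc1ccccc1 | intermediate
17 | (6S,10R)‑dibromophakellstatin | O=C1N[C@H]2n3c(cc(Br)c3Br)C(=O)N3CCC[C@]23N1 | target

## Step count and risks
Total steps: 9. Longest linear sequence: 8 (steps 1, 2, 3, 5, 6, 7, 8, 9, starting from 1).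

**Step 5 (most likely to fail).** The oxidant may attack the enamide directly, the dipole may close through O instead of N, and the facial selectivity may be only moderate. The fallback sets out from 8 (with 11) and comes back at 13.
- The ring is built in two ionic operations. NBS in CH2Cl2 at −20 °C delivers Br+ to C6. The resulting C10 N‑acyliminium ion is captured by an alkoxyurea nitrogen of 11 on the face anti to the silyl ether. This gives the 6‑bromo‑10‑[1,3‑bis(benzyloxy)ureido] tricycle F1.
- Et3N then lets the aminal‑type C6–Br bond ionise, and the second urea nitrogen closes the five‑membered ring. Only cis fusion is possible, whatever the C6–Br configuration, and the product is 13.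

**Step 8.** Bromine abstraction from the dibromopyrrole may compete with deoxygenation. The fallback sets out from 15 and comes back at 16, and it needs no selectivity.
- Excess Bu3SnH/AIBN in refluxing toluene removes the thionocarbonate and both bromines, giving (6R,10S)‑N,N'‑bis(benzyloxy)phakellstatin F2.
- NBS (2 equiv, THF, 0 °C, dark) re‑brominates the two reactive positions (C4 and C5) of the 2‑acylpyrrole, giving 16.

**Step 9.** Partial debromination, or sluggish cleavage of the hindered N–O bond next to C10, may occur. The fallback sets out from 16 and comes back at 17, and it splits the task in two.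
- BCl3 (CH2Cl2, −78 → 0 °C) removes both benzyl groups without any reductant, giving (6R,10S)‑N,N'‑dihydroxydibromophakellstatin F3.
- Buffered aqueous TiCl3 (NaOAc, MeOH, rt) reduces both N–OH groups to N–H, giving 17.

## Further compounds
F1 | step 5 | 6‑bromo‑10‑[1,3‑bis(benzyloxy)ureido] tricycle (C6 epimers, urea N at C10 anti to 12R‑OTBDPS) | O=C1c2cc(Br)c(Br)n2C(Br)[C@@]2(N(OCc3ccccc3)C(=O)NOCc3ccccc3)C[C@@H](O[Si](c3ccccc3)(c3ccccc3)C(C)(C)C)CN12
F2 | step 8 | (6R,10S)‑N,N'‑bis(benzyloxy)phakellstatin | O=C1N(OCc2ccccc2)[C@H]2n3cccc3C(=O)N3CCC[C@]23N1OCc1ccccc1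
F3 | step 9 | (6R,10S)‑N,N'‑dihydroxydibromophakellstatin | O=C1N(O)[C@H]2n3c(cc(Br)c3Br)C(=O)N3CCC[C@]23N1O
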